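**Retrosynthetic overview**
1. The target is the all-trans oxolane (2R,3S,4S,5R): O1, C2 (4-hydroxy-3,5-dimethoxyphenyl), C3 and C4 (CH2OH), C5 (3,4,5-trimethoxyphenyl).
2. Key disconnection: the oxolane, the only ring not bought, is cut at O1–C2 and C4–C5 into 3,4,5-trimethoxybenzaldehyde (O1, C5) and a donor–acceptor cyclopropane (C2, C3, C4). It is closed last by a strain-releasing formal [3+2] cycloaddition.
3. Enabling feature: C2 is benzylic to the electron-rich trioxygenated aryl ring (donor) and stands 1,3 to C4, whose CH2OH carbon can be carried as one ester of a malonate (acceptor). The C2/C4 pair can therefore be tied into a polarised cyclopropane bond, and the para-hydroxyl of the same aryl ring later lets C2 be corrected through a quinone methide.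
4. Stereochemical plan: C3 is set once by organocatalytic cyclopropanation and never touched. C2 is first set cis by inversion and relays its configuration to C5 in the cycloaddition. C4 (ester epimerisation) and C2 (quinone methide) are then equilibrated to the all-trans array.
5. Order of rings: aryl rings bought; temporary cyclopropane (step 3); oxolane (step 5, last ring); then loss of one ester carbon, deprotection, reduction.

Key step: step 5

Remark on the chemistry: the numbering O1, C2 (phenol-bearing), C3, C4, C5 (trimethoxyphenyl-bearing) of line 1 is used in all Why lines. It is assumed that (R)-2-[diphenyl(trimethylsilyloxy)methyl]pyrrolidine directs bromomalonate to the Re face of C-β of enal 3, the usual sense for iminium activation of aryl enals.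

Step 1
Reactants: 1 4-hydroxy-3,5-dimethoxybenzaldehyde (syringaldehyde)
Product: 2 4-(benzyloxy)-3,5-dimethoxybenzaldehyde
Conditions: BnBr, K2CO3, DMF, rt
Reagents that add atoms: benzyl bromide, BrCc1ccccc1
Why: Williamson ether synthesis on the phenoxide masks the phenol as a benzyl ether that should survive every step up to the hydrogenolysis.

Step 2
Reactants: 2 4-(benzyloxy)-3,5-dimethoxybenzaldehyde
Product: 3 (2E)-3-[4-(benzyloxy)-3,5-dimethoxyphenyl]prop-2-enal
Conditions: Ph3P=CHCHO (1.1 equiv), toluene, 90 °C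
Reagents that add atoms: (triphenylphosphoranylidene)acetaldehyde, O=CC=P(c1ccccc1)(c1ccccc1)c1ccccc1
Why: Wittig olefination with a stabilised ylide should give the two-carbon homologated (E)-enal.

Step 3
Reactants: 3 (2E)-3-[4-(benzyloxy)-3,5-dimethoxyphenyl]prop-2-enal; 4 dimethyl 2-bromopropanedioate (dimethyl bromomalonate)
Product: 5 dimethyl (2R,3S)-2-[4-(benzyloxy)-3,5-dimethoxyphenyl]-3-formylcyclopropane-1,1-dicarboxylate (aryl and formyl trans)
Conditions: (R)-2-[diphenyl(trimethylsilyloxy)methyl]pyrrolidine (20 mol %), 2,6-lutidine (1.1 equiv), CH2Cl2, 0 °C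
Reagents that add atoms: none
Why: Organocatalytic Michael-initiated ring closure: the iminium ion shields one face so that bromomalonate should add to the Re face of C-β (aryl carbon R), and the resulting enamine closes the ring by 3-exo-tet alkylation to the trans cyclopropane (formyl carbon S, the future C3).

Step 4
Reactants: 5 dimethyl (2R,3S)-2-[4-(benzyloxy)-3,5-dimethoxyphenyl]-3-formylcyclopropane-1,1-dicarboxylate
Product: 7 dimethyl (2R,3S)-2-[4-(benzyloxy)-3,5-dimethoxyphenyl]-3-({[tert-butyl(diphenyl)silyl]oxy}methyl)cyclopropane-1,1-dicarboxylate, via hydroxymethyl cyclopropane 6 (not isolated)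
Conditions: NaBH4, MeOH/CH2Cl2, −40 °C; AcOH quench, extraction; then TBDPSCl, imidazole, CH2Cl2, 0 °C
Reagents that add atoms: tert-butyl(chloro)diphenylsilane, CC(C)(C)[Si](Cl)(c1ccccc1)c1ccccc1
Why: Chemoselective borohydride reduction of the aldehyde followed at once by silylation of the primary alcohol should leave alcohol 6 no time to lactonise onto the cis ester, and no stereocentre is affected.

Step 5
Reactants: 7 dimethyl (2R,3S)-2-[4-(benzyloxy)-3,5-dimethoxyphenyl]-3-({[tert-butyl(diphenyl)silyl]oxy}methyl)cyclopropane-1,1-dicarboxylate; 8 3,4,5-trimethoxybenzaldehyde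
Product: 10 dimethyl (2S,4S,5S)-5-[4-(benzyloxy)-3,5-dimethoxyphenyl]-4-({[tert-butyl(diphenyl)silyl]oxy}methyl)-2-(3,4,5-trimethoxyphenyl)oxolane-3,3-dicarboxylate, via oxocarbenium malonate zwitterion 9 (not isolated)
Conditions: AlCl3 (15 mol %), 8 (2 equiv), CH2Cl2, 0 °C to rt
Reagents that add atoms: none
Why: AlCl3 chelates the geminal diester of 7 and polarises the C2–C4 cyclopropane bond, the carbonyl oxygen of 8 attacks the benzylic carbon C2 from the back with inversion to give zwitterion 9, and after rotation about C2–C3 the metal-bound malonate adds to the (E)-oxocarbenium carbon C5, so that strain release drives formation of the O1–C2 and C4–C5 bonds in one operation. The closest known reaction type is the Lewis-acid-catalysed formal [3+2] cycloaddition of 2-aryl and 2,3-disubstituted cyclopropane-1,1-diesters with aryl aldehydes, which gives 2,5-cis oxolanes with transfer of the cyclopropane configuration. The oxolane, the only ring closed, forms by an intermolecular SN2-type C–O alkylation followed by an aldol-type 5-(enolexo)-endo-trig C–C closure through an envelope transition state. C2 is set by inversion of the (R)-benzylic carbon of 7 and so becomes (S) with the aryl group cis to the C3 side chain, C5 is set cis to the C2 aryl group because both aryl groups take pseudo-equatorial places in that envelope, and C3 is not touched. The step needs SN2 opening instead of ionisation and a 2,5-cis closure, which the substrate should secure through a benzylic aryl group that is only a moderate donor (its para-oxygen is twisted out of conjugation by the two flanking methoxy groups), a non-participating silyl ether at C3 and an electron-rich aldehyde that is a good oxygen nucleophile. The 2,3-cis relation formed here is not that of the target, but the configuration it relays to C5 is final and C2 itself is corrected in step 8.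

Step 6
Reactants: 10 dimethyl (2S,4S,5S)-5-[4-(benzyloxy)-3,5-dimethoxyphenyl]-4-({[tert-butyl(diphenyl)silyl]oxy}methyl)-2-(3,4,5-trimethoxyphenyl)oxolane-3,3-dicarboxylate
Product: 12 methyl (2R,3R,4S,5S)-5-[4-(benzyloxy)-3,5-dimethoxyphenyl]-4-({[tert-butyl(diphenyl)silyl]oxy}methyl)-2-(3,4,5-trimethoxyphenyl)oxolane-3-carboxylate, via C4-epimeric monoester 11 (not isolated)
Conditions: LiCl, H2O, DMSO, 150 °C; then NaOMe (cat.), MeOH, rt
Reagents that add atoms: none
Why: Krapcho dealkoxycarbonylation removes one ester and protonation on the open face should first give mainly epimer 11, which methoxide equilibrates through the ester enolate to 12, the only C4 epimer with the ester trans to both the C3 and the C5 substituent.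

Step 7
Reactants: 12 methyl (2R,3R,4S,5S)-5-[4-(benzyloxy)-3,5-dimethoxyphenyl]-4-({[tert-butyl(diphenyl)silyl]oxy}methyl)-2-(3,4,5-trimethoxyphenyl)oxolane-3-carboxylate
Product: 13 methyl (2R,3R,4S,5S)-4-({[tert-butyl(diphenyl)silyl]oxy}methyl)-5-(4-hydroxy-3,5-dimethoxyphenyl)-2-(3,4,5-trimethoxyphenyl)oxolane-3-carboxylate
Conditions: H2 (1 atm), Pd/C, EtOAc, rt, stopped at full debenzylation
Reagents that add atoms: none
Why: Hydrogenolysis of the aryl benzyl ether is much faster than that of the ring benzylic C–O bonds, so the phenol should be freed without change at any stereocentre.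

Step 8
Reactants: 13 methyl (2R,3R,4S,5S)-4-({[tert-butyl(diphenyl)silyl]oxy}methyl)-5-(4-hydroxy-3,5-dimethoxyphenyl)-2-(3,4,5-trimethoxyphenyl)oxolane-3-carboxylate
Product: 15 methyl (2R,3R,4S,5R)-4-({[tert-butyl(diphenyl)silyl]oxy}methyl)-5-(4-hydroxy-3,5-dimethoxyphenyl)-2-(3,4,5-trimethoxyphenyl)oxolane-3-carboxylate, via ring-opened quinone methide 14 (not isolated)
Conditions: CSA (20 mol %), CH2Cl2 (dilute), rt
Reagents that add atoms: none
Why: Acid-catalysed epimerisation of a para-hydroxybenzylic ether: reversible heterolysis of the C2–O1 bond, assisted by the para-hydroxyl, gives quinone methide 14, and its reversible 5-exo-trig reclosure by the C5 hydroxyl (oxa-1,6-addition) should settle C2 with the aryl group trans to the bulky C3 substituent, while C3, C4 and C5 are not touched.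

Step 9
Reactants: 15 methyl (2R,3R,4S,5R)-4-({[tert-butyl(diphenyl)silyl]oxy}methyl)-5-(4-hydroxy-3,5-dimethoxyphenyl)-2-(3,4,5-trimethoxyphenyl)oxolane-3-carboxylate
Product: 16 [(2R,3S,4S,5R)-4-({[tert-butyl(diphenyl)silyl]oxy}methyl)-5-(4-hydroxy-3,5-dimethoxyphenyl)-2-(3,4,5-trimethoxyphenyl)oxolan-3-yl]methanol
Conditions: LiAlH4 (excess), THF, 0 °C
Reagents that add atoms: none
Why: Hydride reduction of the ester to the primary alcohol (the phenol is carried as its phenoxide) proceeds without enolisation, so C4 should keep its configuration.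

Step 10
Reactants: 16 [(2R,3S,4S,5R)-4-({[tert-butyl(diphenyl)silyl]oxy}methyl)-5-(4-hydroxy-3,5-dimethoxyphenyl)-2-(3,4,5-trimethoxyphenyl)oxolan-3-yl]methanol
Product: 17 4-[(2R,3S,4S,5R)-3,4-bis(hydroxymethyl)-5-(3,4,5-trimethoxyphenyl)oxolan-2-yl]-2,6-dimethoxyphenol
Conditions: TBAF, AcOH (1:1), THF, rt
Reagents that add atoms: none
Why: Fluoride-induced desilylation, buffered so that neither phenoxide nor acid can reopen the para-hydroxybenzylic ether next to the now free C4 hydroxymethyl group, should give the target with all four stereocentres as set.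

**Compound list**
1 | 4-hydroxy-3,5-dimethoxybenzaldehyde (syringaldehyde) | COc1cc(C=O)cc(OC)c1O | starting material
2 | 4-(benzyloxy)-3,5-dimethoxybenzaldehyde | COc1cc(C=O)cc(OC)c1OCc2ccccc2 | intermediate
3 | (2E)-3-[4-(benzyloxy)-3,5-dimethoxyphenyl]prop-2-enal | COc1cc(/C=C/C=O)cc(OC)c1OCc2ccccc2 | intermediate
4 | dimethyl 2-bromopropanedioate (dimethyl bromomalonate) | COC(=O)C(Br)C(=O)OC | starting material
5 | dimethyl (2R,3S)-2-[4-(benzyloxy)-3,5-dimethoxyphenyl]-3-formylcyclopropane-1,1-dicarboxylate | COC(=O)C1(C(=O)OC)[C@@H](c2cc(OC)c(OCc3ccccc3)c(OC)c2)[C@@H]1C=O | intermediate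
6 | dimethyl (2R,3S)-2-[4-(benzyloxy)-3,5-dimethoxyphenyl]-3-(hydroxymethyl)cyclopropane-1,1-dicarboxylate | COC(=O)C1(C(=O)OC)[C@@H](c2cc(OC)c(OCc3ccccc3)c(OC)c2)[C@@H]1CO | intermediate
7 | dimethyl (2R,3S)-2-[4-(benzyloxy)-3,5-dimethoxyphenyl]-3-({[tert-butyl(diphenyl)silyl]oxy}methyl)cyclopropane-1,1-dicarboxylate | COC(=O)C1(C(=O)OC)[C@@H](c2cc(OC)c(OCc3ccccc3)c(OC)c2)[C@@H]1CO[Si](c4ccccc4)(c5ccccc5)C(C)(C)C | intermediate
8 | 3,4,5-trimethoxybenzaldehyde | COc1cc(C=O)cc(OC)c1OC | starting material
9 | oxocarbenium malonate zwitterion (aldehyde oxygen of 8 bonded to C2 with inversion; C2 S, C3 S; metal-bound in the flask) | COC(=O)[C-](C(=O)OC)[C@@H](CO[Si](c1ccccc1)(c2ccccc2)C(C)(C)C)[C@@H](c3cc(OC)c(OCc4ccccc4)c(OC)c3)[O+]=Cc5cc(OC)c(OC)c(OC)c5 | intermediate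
10 | dimethyl (2S,4S,5S)-5-[4-(benzyloxy)-3,5-dimethoxyphenyl]-4-({[tert-butyl(diphenyl)silyl]oxy}methyl)-2-(3,4,5-trimethoxyphenyl)oxolane-3,3-dicarboxylate | COc1cc(cc(OC)c1OCc2ccccc2)[C@H]3O[C@@H](c4cc(OC)c(OC)c(OC)c4)C(C(=O)OC)(C(=O)OC)[C@H]3CO[Si](c5ccccc5)(c6ccccc6)C(C)(C)C | intermediate
11 | methyl (2R,3S,4S,5S)-5-[4-(benzyloxy)-3,5-dimethoxyphenyl]-4-({[tert-butyl(diphenyl)silyl]oxy}methyl)-2-(3,4,5-trimethoxyphenyl)oxolane-3-carboxylate (C4 epimer of 12) | COc1cc(cc(OC)c1OCc2ccccc2)[C@H]3O[C@@H](c4cc(OC)c(OC)c(OC)c4)[C@@H](C(=O)OC)[C@H]3CO[Si](c5ccccc5)(c6ccccc6)C(C)(C)C | intermediate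
12 | methyl (2R,3R,4S,5S)-5-[4-(benzyloxy)-3,5-dimethoxyphenyl]-4-({[tert-butyl(diphenyl)silyl]oxy}methyl)-2-(3,4,5-trimethoxyphenyl)oxolane-3-carboxylate | COc1cc(cc(OC)c1OCc2ccccc2)[C@H]3O[C@@H](c4cc(OC)c(OC)c(OC)c4)[C@H](C(=O)OC)[C@H]3CO[Si](c5ccccc5)(c6ccccc6)C(C)(C)C | intermediate
13 | methyl (2R,3R,4S,5S)-4-({[tert-butyl(diphenyl)silyl]oxy}methyl)-5-(4-hydroxy-3,5-dimethoxyphenyl)-2-(3,4,5-trimethoxyphenyl)oxolane-3-carboxylate | COc1cc(cc(OC)c1O)[C@H]2O[C@@H](c3cc(OC)c(OC)c(OC)c3)[C@H](C(=O)OC)[C@H]2CO[Si](c4ccccc4)(c5ccccc5)C(C)(C)C | intermediate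
14 | ring-opened quinone methide: methyl (2R,3S)-3-({[tert-butyl(diphenyl)silyl]oxy}methyl)-4-(3,5-dimethoxy-4-oxocyclohexa-2,5-dien-1-ylidene)-2-[(R)-hydroxy(3,4,5-trimethoxyphenyl)methyl]butanoate | COC1=CC(=C[C@H](CO[Si](c2ccccc2)(c3ccccc3)C(C)(C)C)[C@@H](C(=O)OC)[C@@H](O)c4cc(OC)c(OC)c(OC)c4)C=C(OC)C1=O | intermediate
15 | methyl (2R,3R,4S,5R)-4-({[tert-butyl(diphenyl)silyl]oxy}methyl)-5-(4-hydroxy-3,5-dimethoxyphenyl)-2-(3,4,5-trimethoxyphenyl)oxolane-3-carboxylate (all-trans) | COc1cc(cc(OC)c1O)[C@@H]2O[C@@H](c3cc(OC)c(OC)c(OC)c3)[C@H](C(=O)OC)[C@H]2CO[Si](c4ccccc4)(c5ccccc5)C(C)(C)C | intermediate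
16 | [(2R,3S,4S,5R)-4-({[tert-butyl(diphenyl)silyl]oxy}methyl)-5-(4-hydroxy-3,5-dimethoxyphenyl)-2-(3,4,5-trimethoxyphenyl)oxolan-3-yl]methanol | COc1cc(cc(OC)c1O)[C@@H]2O[C@@H](c3cc(OC)c(OC)c(OC)c3)[C@H](CO)[C@H]2CO[Si](c4ccccc4)(c5ccccc5)C(C)(C)C | intermediate
17 | 4-[(2R,3S,4S,5R)-3,4-bis(hydroxymethyl)-5-(3,4,5-trimethoxyphenyl)oxolan-2-yl]-2,6-dimethoxyphenol | COc1cc([C@@H]2O[C@@H](c3cc(OC)c(OC)c(OC)c3)[C@H](CO)[C@H]2CO)cc(OC)c1O | target

**Totals**
Total step count: 10. Longest linear sequence: 10 steps from 1 (4 and 8 are bought and enter directly).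

**Steps most likely to fail**

Step 5. The activated cyclopropane may ionise to a free benzylic cation before the aldehyde attacks, which would lose the inversion that relays configuration from C2 to C5. The closure may also show poor 2,5-cis selectivity, or the Lewis acid may cleave the benzyl ether. The fallback separates C–O from C–C bond formation and sets out from 7. Ring opening with (3,4,5-trimethoxyphenyl)methanol (Cu(OTf)2 cat., CH2Cl2, 0 °C) uses a much better oxygen nucleophile than the aldehyde, so SN2 opening with inversion can be run cold, and should give benzylic ether malonate F1. DDQ (CH2Cl2, 4 Å molecular sieves) should then remove hydride from the trimethoxybenzylic CH2 to form the same oxocarbenium ion as in 9. The tethered malonate closes onto it (oxidative cross-dehydrogenative cyclisation of a benzylic ether with a 1,3-dicarbonyl nucleophile), and the route is rejoined at 10.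

Step 8. The C2 cation or quinone methide may be captured irreversibly by the trimethoxyphenyl ring (Friedel–Crafts closure to an aryltetralin), or the equilibrium may not lie far enough on the trans side. The fallback opens and re-closes the ring under neutral conditions and sets out from 12, so it also covers over-reduction in step 7. Prolonged hydrogenolysis (H2, Pd/C, EtOH, AcOH cat.) should remove the benzyl group and then cleave the activated para-hydroxybenzylic C2–O1 bond, giving seco hydroxy ester F2 with C3, C4 and C5 intact. Ag2O (CH2Cl2, rt) should oxidise the 4-alkyl-2,6-dimethoxyphenol to quinone methide 14. The C5 hydroxyl then adds in a kinetic 5-exo-trig oxa-1,6-addition anti to the C3 substituent, and the route is rejoined at 15.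

Step 6. At 150 °C the β-alkoxy malonate may open by elimination or retro-aldol cleavage, which would endanger C5, or the silyl ether may be lost. The fallback sets out from 10. Mono-saponification of the less hindered ester (KOH 1 equiv, MeOH/THF/H2O, rt) should give half-ester F3. Decarboxylation of this malonic half-acid (Et3N, toluene, 90 °C) should give a mixture of 11 and 12, and the methoxide equilibration of step 6 brings it to 12.

Further compounds
F1 | step 5 | dimethyl 2-[(1S,2S)-1-[4-(benzyloxy)-3,5-dimethoxyphenyl]-3-{[tert-butyl(diphenyl)silyl]oxy}-1-[(3,4,5-trimethoxyphenyl)methoxy]propan-2-yl]propanedioate | COC(=O)C(C(=O)OC)[C@@H](CO[Si](c1ccccc1)(c2ccccc2)C(C)(C)C)[C@@H](c3cc(OC)c(OCc4ccccc4)c(OC)c3)OCc5cc(OC)c(OC)c(OC)c5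
F2 | step 8 | methyl (2R,3S)-3-({[tert-butyl(diphenyl)silyl]oxy}methyl)-4-(4-hydroxy-3,5-dimethoxyphenyl)-2-[(R)-hydroxy(3,4,5-trimethoxyphenyl)methyl]butanoate | COc1cc(C[C@H](CO[Si](c2ccccc2)(c3ccccc3)C(C)(C)C)[C@@H](C(=O)OC)[C@@H](O)c4cc(OC)c(OC)c(OC)c4)cc(OC)c1O
F3 | step 6 | (2S,3S,4S,5S)-5-[4-(benzyloxy)-3,5-dimethoxyphenyl]-4-({[tert-butyl(diphenyl)silyl]oxy}methyl)-3-(methoxycarbonyl)-2-(3,4,5-trimethoxyphenyl)oxolane-3-carboxylic acid | COc1cc(cc(OC)c1OCc2ccccc2)[C@H]3O[C@@H](c4cc(OC)c(OC)c(OC)c4)[C@](C(=O)OC)(C(=O)O)[C@H]3CO[Si](c5ccccc5)(c6ccccc6)C(C)(C)C
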